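**Retrosynthetic overview**

1. The target is reached by acid removal of a tert-butyl ester and a silyl ether from 31; the inter-half ester bond of 31 comes from the carboxylate of acid 15 opening the spiro-epoxide of lactone 30 at its CH2 carbon, which also frees the tertiary alcohol.
2. Acid 15 (cyclohexenyl half): the E-2-(hydroxymethyl)acrylate is built on 1,1-dibromoalkene 13 by two successive palladium couplings — a site-selective hydroxycarbonylation of the C–Br bond trans to the ring, then a Stille hydroxymethylation of the cis C–Br bond.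
3. Lactone 30 (bicyclic half): the seven-membered lactone is closed last by ring-closing metathesis; the cis acid/vinyl pair comes from cleaving a cyclobutane made by enone–allene [2+2] photocycloaddition, and the tertiary C–O centre from a convex-face sulfonium ylide epoxidation.
4. Both halves start from (S)-cryptone 4, made in one pot from 3-methylbutanal and but-3-en-2-one; its single stereocentre controls all the others.
5. Ring order: cyclohexenone, then (half A) temporary cyclobutane, spiro-epoxide, oxepinone; ring B is the cryptone ring itself.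

Assumption: the configuration is read from the SMILES as (5aR,6S,9R,9aS) in the benzoxepinone half, (1S,6S) in the cyclohexenyl half, with an E acrylate.

**Route**

Step 1
Reactants: 1 3-methylbutanal; 2 but-3-en-2-one
Product: 4 (4S)-4-(propan-2-yl)cyclohex-2-en-1-one ((S)-cryptone), via keto aldehyde 3 (not isolated)
Conditions: (S)-2-[diphenyl(trimethylsilyloxy)methyl]pyrrolidine (5 mol %), ethyl 3,4-dihydroxybenzoate (20 mol %), neat, 4 °C; then KOH, Bu4NOH (cat.), THF–Et2O–H2O, reflux
Reagents that add atoms: none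
Why: Enamine-catalysed asymmetric Michael addition (the bulky silyloxydiphenylmethyl group shields one enamine face and sets the isopropyl-bearing centre S) followed by intramolecular aldol condensation (Robinson-type annulation).

Step 2
Reactants: 4 (S)-cryptone; 5 vinylmagnesium bromide (CH2=CHMgBr)
Product: 7 (3S,4S)-3-ethenyl-4-(propan-2-yl)cyclohex-1-en-1-yl trifluoromethanesulfonate, via magnesium enolate 6 (not isolated)
Conditions: CuBr·SMe2 (10 mol %), THF, -78 °C; then N-(5-chloropyridin-2-yl)bis(trifluoromethanesulfonimide), -78 to 0 °C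
Reagents that add atoms: N-(5-chloropyridin-2-yl)bis(trifluoromethanesulfonimide) (Comins' reagent), FC(F)(F)S(=O)(=O)N(c1ccc(Cl)cn1)S(=O)(=O)C(F)(F)F
Why: Copper-catalysed conjugate addition of the vinyl Grignard reagent occurs anti to the C4 isopropyl group (trans-3,4), and the regiodefined enolate is trapped on oxygen as the enol triflate.

Step 3
Reactants: 7 enol triflate
Product: 8 methyl (3S,4S)-3-ethenyl-4-(propan-2-yl)cyclohex-1-ene-1-carboxylate
Conditions: Pd(OAc)2 (5 mol %), PPh3 (10 mol %), CO (1 atm), MeOH, Et3N, DMF, 60 °C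
Reagents that add atoms: carbon monoxide, [C-]#[O+]; methanol, CO
Why: Palladium-catalysed alkoxycarbonylation of an alkenyl triflate (oxidative addition, CO insertion, methanolysis); no stereocentre is touched.

Step 4
Reactants: 8 diene ester
Product: 10 methyl (3S,4S)-3-formyl-4-(propan-2-yl)cyclohex-1-ene-1-carboxylate, via diol 9 (not isolated)
Conditions: OsO4 (2 mol %), NaIO4 (4 equiv), 2,6-lutidine, 1,4-dioxane–H2O 3:1, rt
Reagents that add atoms: osmium tetroxide, O=[Os](=O)(=O)=O (oxygen carrier); sodium periodate, [Na+].[O-]I(=O)(=O)=O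
Why: Lemieux–Johnson oxidative cleavage; OsO4 dihydroxylates the electron-rich vinyl group in preference to the conjugated trisubstituted enoate, and lutidine buffering keeps the trans aldehyde from epimerising.

Step 5
Reactants: 10 aldehyde
Product: 11 methyl (3S,4S)-3-(2,2-dibromoethenyl)-4-(propan-2-yl)cyclohex-1-ene-1-carboxylate
Conditions: CBr4 (2 equiv), PPh3 (4 equiv), CH2Cl2, 0 °C
Reagents that add atoms: carbon tetrabromide, BrC(Br)(Br)Br
Why: Ramirez dibromo-olefination (first stage of the Corey–Fuchs sequence) under neutral conditions that leave the alpha stereocentre untouched.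

Step 6
Reactants: 11 dibromoalkene ester
Product: 12 [(3S,4S)-3-(2,2-dibromoethenyl)-4-(propan-2-yl)cyclohex-1-en-1-yl]methanol
Conditions: iBu2AlH (2.5 equiv), CH2Cl2, -78 °C; aq. potassium sodium tartrate
Reagents that add atoms: none
Why: 1,2-Reduction of the conjugated ester to the allylic alcohol by the aluminium hydride; the dibromoalkene is inert at -78 °C.

Step 7
Reactants: 12 allylic alcohol
Product: 13 tert-butyl{[(3S,4S)-3-(2,2-dibromoethenyl)-4-(propan-2-yl)cyclohex-1-en-1-yl]methoxy}dimethylsilane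
Conditions: t-BuMe2SiCl, imidazole, CH2Cl2, rt
Reagents that add atoms: tert-butyldimethylsilyl chloride, CC(C)(C)[Si](C)(C)Cl
Why: Standard silylation of the primary alcohol so that only water acts as the oxygen nucleophile in the next step.

Step 8
Reactants: 13 dibromoalkene
Product: 14 (2Z)-2-bromo-3-[(1S,6S)-3-{[(tert-butyldimethylsilyl)oxy]methyl}-6-(propan-2-yl)cyclohex-2-en-1-yl]prop-2-enoic acid
Conditions: Pd(OAc)2 (5 mol %), Xantphos (7.5 mol %), CO (1 atm), H2O (20 equiv), iPr2NEt (3 equiv), 1,4-dioxane, 45 °C; citric acid work-up (pH 4–5)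
Reagents that add atoms: carbon monoxide, [C-]#[O+]; water, O
Why: Proposed new method: site-selective hydroxycarbonylation of a 1,1-dibromoalkene, in which zerovalent palladium should insert into the C–Br bond trans to the ring (the less hindered one, as in the established trans-selective Stille, Suzuki and Negishi mono-couplings of 1,1-dibromoalkenes), CO insertion gives an acylpalladium bromide that water and amine cleave to the carboxylate, and the second C–Br bond (cis to the ring, now on a carbon carrying an anionic carboxylate) is sterically and electronically slow to react, so the reaction should stop at the (Z)-2-bromoacrylic acid and thereby fix the alkene geometry; the closest known reaction type is the palladium-catalysed hydroxy- or alkoxycarbonylation of simple alkenyl bromides.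

Step 9
Reactants: 14 bromoacrylic acid
Product: 15 (2E)-3-[(1S,6S)-3-{[(tert-butyldimethylsilyl)oxy]methyl}-6-(propan-2-yl)cyclohex-2-en-1-yl]-2-(hydroxymethyl)prop-2-enoic acid
Conditions: Pd(PPh3)4 (5 mol %), Bu3SnCH2OH (1.5 equiv), iPr2NEt (1.2 equiv), 1,4-dioxane, 85 °C
Reagents that add atoms: (tributylstannyl)methanol, CCCC[Sn](CCCC)(CCCC)CO
Why: Stille coupling (Kosugi hydroxymethylation) proceeds with retention at the remaining C–Br bond, so CH2OH ends cis to the ring and the acid trans, i.e. the E acrylate of the target.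

Step 10
Reactants: 16 2-(bromomethyl)prop-2-enoic acid
Product: 17 tert-butyl 2-(bromomethyl)prop-2-enoate
Conditions: tert-butyl 2,2,2-trichloroacetimidate (2 equiv), BF3·OEt2 (5 mol %), CH2Cl2–cyclohexane, rt
Reagents that add atoms: tert-butyl 2,2,2-trichloroacetimidate, CC(C)(C)OC(=N)C(Cl)(Cl)Cl
Why: Acid-catalysed tert-butylation of the carboxylic acid by tert-butyl cation transfer from the imidate.

Step 11
Reactants: 4 (S)-cryptone; 18 propa-1,2-diene (allene)
Product: 19 (1R,5S,6S)-8-methylidene-5-(propan-2-yl)bicyclo[4.2.0]octan-2-one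
Conditions: hν (medium-pressure Hg lamp, Pyrex filter), allene (10 equiv), THF, -78 °C; then basic Al2O3, Et2O, rt
Reagents that add atoms: none
Why: Enone–allene [2+2] photocycloaddition: head-to-head regiochemistry puts the methylidene carbon on the alpha carbon, the allene adds to the face opposite the isopropyl group, and the cis ring fusion (any trans isomer is epimerised on Al2O3) makes the two new C–C bonds cis to each other.

Step 12
Reactants: 19 bicyclic ketone
Product: 20 (1R,2R,5S,6S)-8-methylidene-5-(propan-2-yl)spiro[bicyclo[4.2.0]octane-2,2'-oxirane]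
Conditions: Me3SI (1.5 equiv), KN(SiMe3)2 (1.4 equiv), THF, -10 to 0 °C
Reagents that add atoms: trimethylsulfonium iodide, C[S+](C)C.[I-]
Why: Corey–Chaykovsky epoxidation; the sulfonium ylide attacks the ketone axially from the convex face, anti to the cyclobutane, so the new CH2 is trans and the oxygen cis to C8, which sets the future tertiary carbinol centre.

Step 13
Reactants: 20 methylidene epoxide
Product: 22 (1S,2R,5S,6S)-5-(propan-2-yl)spiro[bicyclo[4.2.0]octane-2,2'-oxiran]-8-one, via ozonide 21 (not isolated)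
Conditions: O3, CH2Cl2, -78 °C; then PPh3, -78 °C to rt
Reagents that add atoms: ozone, [O-][O+]=O
Why: Ozonolysis of the 1,1-disubstituted alkene with reductive work-up gives the cyclobutanone; the epoxide is inert to ozone.

Step 14
Reactants: 22 cyclobutanone
Product: 24 trimethyl{[(1S,2R,5S,6R)-5-(propan-2-yl)spiro[bicyclo[4.2.0]oct-7-ene-2,2'-oxiran]-8-yl]oxy}silane, via lithium enolate 23 (not isolated)
Conditions: LiN(iPr)2 (1.15 equiv) premixed with Me3SiCl (1.5 equiv), THF, -78 °C; Et3N, pentane filtration, used crude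
Reagents that add atoms: chlorotrimethylsilane, C[Si](C)(C)Cl
Why: Kinetic deprotonation at the unhindered C7 methylene (the C1 methine is flanked by the spiro centre) with in situ O-silylation gives the 1-siloxycyclobutene regioselectively, and the low temperature suppresses beta-opening of the epoxide.

Step 15
Reactants: 24 silyl enol ether
Product: 27 (3R,4S,5S,6S)-5-formyl-6-(propan-2-yl)-1-oxaspiro[2.5]octane-4-carboxylic acid, via ozonide 25 (not isolated), via silyl ester 26 (not isolated)
Conditions: O3, CH2Cl2, -78 °C; Me2S, to rt; then THF–pH 5 phosphate buffer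
Reagents that add atoms: ozone, [O-][O+]=O
Why: Ozonolysis of the silyl enol ether cleaves C7–C8 to a silyl ester and an aldehyde that stay cis on the cyclohexane (both centres were set in step 11), and mild hydrolysis frees the acid.

Step 16
Reactants: 27 acid aldehyde
Product: 28 (3R,4S,5S,6S)-5-ethenyl-6-(propan-2-yl)-1-oxaspiro[2.5]octane-4-carboxylic acid
Conditions: Ph3PCH3Br (3.0 equiv), KN(SiMe3)2 (2.9 equiv), THF, -78 to 0 °C; acidify to pH 4
Reagents that add atoms: methyltriphenylphosphonium bromide, C[P+](c1ccccc1)(c1ccccc1)c1ccccc1.[Br-]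
Why: Wittig methylenation of the aldehyde with the acid carried as its carboxylate; no stereocentre is affected at low temperature.

Step 17
Reactants: 28 vinyl acid; 17 tert-butyl 2-(bromomethyl)prop-2-enoate
Product: 29 2-(tert-butoxycarbonyl)prop-2-en-1-yl (3R,4S,5S,6S)-5-ethenyl-6-(propan-2-yl)-1-oxaspiro[2.5]octane-4-carboxylate
Conditions: Cs2CO3 (0.55 equiv), DMF, 0 °C to rt
Reagents that add atoms: none
Why: Carboxylate O-alkylation with the allylic bromide (SN2 and SN2' give the same product), fast enough at 0 °C to outrun any attack of the carboxylate on the epoxide.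

Step 18
Reactants: 29 diene ester
Product: 30 tert-butyl (5aR,6S,9R,9aS)-1-oxo-6-(propan-2-yl)-1,3,5a,6,7,8,9,9a-octahydrospiro[2-benzoxepine-9,2'-oxirane]-4-carboxylate
Conditions: second-generation Grubbs catalyst RuCl2(=CHPh)(PCy3)(1,3-dimesitylimidazolidin-2-ylidene) (5 mol %), CH2Cl2 (5 mM), 40 °C
Reagents that add atoms: none
Why: Ring-closing metathesis between the vinyl group and the 1,1-disubstituted acrylate, held cis on the cyclohexane, closes the seven-membered lactone and fixes the ring alkene geometry.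

Step 19
Reactants: 30 spiro-epoxide lactone; 15 hydroxymethyl acrylic acid (1.3 equiv)
Product: 31 tert-butyl (5aR,6S,9R,9aS)-9-({[(2E)-3-[(1S,6S)-3-{[(tert-butyldimethylsilyl)oxy]methyl}-6-(propan-2-yl)cyclohex-2-en-1-yl]-2-(hydroxymethyl)prop-2-enoyl]oxy}methyl)-9-hydroxy-1-oxo-6-(propan-2-yl)-1,3,5a,6,7,8,9,9a-octahydro-2-benzoxepine-4-carboxylate
Conditions: Cs2CO3 (0.2 equiv), DMF, 60 °C
Reagents that add atoms: none
Why: Base-catalysed carboxylate opening of the 2,2-disubstituted epoxide at its CH2 carbon (SN2) forms the inter-half ester and liberates the tertiary alcohol with retention at C9, the excess acid protonating the alkoxide at once.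

Step 20
Reactants: 31 protected coupled product
Product: 32 (5aR,6S,9R,9aS)-9-hydroxy-9-({[(2E)-2-(hydroxymethyl)-3-[(1S,6S)-3-(hydroxymethyl)-6-(propan-2-yl)cyclohex-2-en-1-yl]prop-2-enoyl]oxy}methyl)-1-oxo-6-(propan-2-yl)-1,3,5a,6,7,8,9,9a-octahydro-2-benzoxepine-4-carboxylic acid (CNP0361406.4)
Conditions: CF3CO2H–CH2Cl2–H2O (5:10:1), 0 °C to rt; then MeOH, aq. NaHCO3 to pH 7, 0 °C
Reagents that add atoms: none
Why: Acidolysis cleaves the tert-butyl ester (loss of isobutene) and the primary silyl ether in one operation, and the brief neutral methanolysis removes any trifluoroacetate esters.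

**Compound list**

1 | 3-methylbutanal | CC(C)CC=O | starting material
2 | but-3-en-2-one | CC(=O)C=C | starting material
3 | (2S)-5-oxo-2-(propan-2-yl)hexanal | CC(C)[C@@H](C=O)CCC(C)=O | intermediate
4 | (4S)-4-(propan-2-yl)cyclohex-2-en-1-one ((S)-cryptone) | CC(C)[C@H]1C=CC(=O)CC1 | intermediate
5 | vinylmagnesium bromide | C=C[Mg]Br | starting material
6 | bromomagnesium enolate of (3S,4S)-3-ethenyl-4-(propan-2-yl)cyclohexanone (C1=C2 enolate) | C=C[C@@H]1C=C(O[Mg]Br)CC[C@H]1C(C)C | intermediate
7 | (3S,4S)-3-ethenyl-4-(propan-2-yl)cyclohex-1-en-1-yl trifluoromethanesulfonate | C=C[C@@H]1C=C(OS(=O)(=O)C(F)(F)F)CC[C@H]1C(C)C | intermediate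
8 | methyl (3S,4S)-3-ethenyl-4-(propan-2-yl)cyclohex-1-ene-1-carboxylate | C=C[C@@H]1C=C(C(=O)OC)CC[C@H]1C(C)C | intermediate
9 | methyl (3S,4S)-3-(1,2-dihydroxyethyl)-4-(propan-2-yl)cyclohex-1-ene-1-carboxylate (both carbinol epimers) | OCC(O)[C@@H]1C=C(C(=O)OC)CC[C@H]1C(C)C | intermediate
10 | methyl (3S,4S)-3-formyl-4-(propan-2-yl)cyclohex-1-ene-1-carboxylate | O=C[C@@H]1C=C(C(=O)OC)CC[C@H]1C(C)C | intermediate
11 | methyl (3S,4S)-3-(2,2-dibromoethenyl)-4-(propan-2-yl)cyclohex-1-ene-1-carboxylate | BrC(Br)=C[C@@H]1C=C(C(=O)OC)CC[C@H]1C(C)C | intermediate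
12 | [(3S,4S)-3-(2,2-dibromoethenyl)-4-(propan-2-yl)cyclohex-1-en-1-yl]methanol | BrC(Br)=C[C@@H]1C=C(CO)CC[C@H]1C(C)C | intermediate
13 | tert-butyl{[(3S,4S)-3-(2,2-dibromoethenyl)-4-(propan-2-yl)cyclohex-1-en-1-yl]methoxy}dimethylsilane | BrC(Br)=C[C@@H]1C=C(CO[Si](C)(C)C(C)(C)C)CC[C@H]1C(C)C | intermediate
14 | (2Z)-2-bromo-3-[(1S,6S)-3-{[(tert-butyldimethylsilyl)oxy]methyl}-6-(propan-2-yl)cyclohex-2-en-1-yl]prop-2-enoic acid | OC(=O)/C(Br)=C/[C@@H]1C=C(CO[Si](C)(C)C(C)(C)C)CC[C@H]1C(C)C | intermediate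
15 | (2E)-3-[(1S,6S)-3-{[(tert-butyldimethylsilyl)oxy]methyl}-6-(propan-2-yl)cyclohex-2-en-1-yl]-2-(hydroxymethyl)prop-2-enoic acid | OC(=O)/C(CO)=C/[C@@H]1C=C(CO[Si](C)(C)C(C)(C)C)CC[C@H]1C(C)C | intermediate
16 | 2-(bromomethyl)prop-2-enoic acid | OC(=O)C(=C)CBr | starting material
17 | tert-butyl 2-(bromomethyl)prop-2-enoate | CC(C)(C)OC(=O)C(=C)CBr | intermediate
18 | propa-1,2-diene (allene) | C=C=C | starting material
19 | (1R,5S,6S)-8-methylidene-5-(propan-2-yl)bicyclo[4.2.0]octan-2-one (cis-fused, cyclobutane anti to isopropyl) | CC(C)[C@@H]1CCC(=O)[C@H]2C(=C)C[C@@H]12 | intermediate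
20 | (1R,2R,5S,6S)-8-methylidene-5-(propan-2-yl)spiro[bicyclo[4.2.0]octane-2,2'-oxirane] | CC(C)[C@@H]1CC[C@]3(CO3)[C@H]2C(=C)C[C@@H]12 | intermediate
21 | spiro 1,2,4-trioxolane (ozonide) of 20 at C8 | CC(C)[C@@H]1CC[C@]3(CO3)[C@H]2C4(OCOO4)C[C@@H]12 | intermediate
22 | (1S,2R,5S,6S)-5-(propan-2-yl)spiro[bicyclo[4.2.0]octane-2,2'-oxiran]-8-one | CC(C)[C@@H]1CC[C@]3(CO3)[C@H]2C(=O)C[C@@H]12 | intermediate
23 | lithium C7=C8 enolate of 22 | CC(C)[C@@H]1CC[C@]3(CO3)[C@H]2C(O[Li])=C[C@@H]12 | intermediate
24 | trimethyl{[(1S,2R,5S,6R)-5-(propan-2-yl)spiro[bicyclo[4.2.0]oct-7-ene-2,2'-oxiran]-8-yl]oxy}silane | CC(C)[C@@H]1CC[C@]3(CO3)[C@H]2C(O[Si](C)(C)C)=C[C@@H]12 | intermediate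
25 | bridged 1,2,4-trioxolane (ozonide) of 24 across C7/C8 | CC(C)[C@@H]1CC[C@]3(CO3)[C@H]2C4(O[Si](C)(C)C)OOC(O4)[C@@H]12 | intermediate
26 | trimethylsilyl (3R,4S,5S,6S)-5-formyl-6-(propan-2-yl)-1-oxaspiro[2.5]octane-4-carboxylate | CC(C)[C@@H]1CC[C@]3(CO3)[C@@H](C(=O)O[Si](C)(C)C)[C@H]1C=O | intermediate
27 | (3R,4S,5S,6S)-5-formyl-6-(propan-2-yl)-1-oxaspiro[2.5]octane-4-carboxylic acid | CC(C)[C@@H]1CC[C@]3(CO3)[C@@H](C(=O)O)[C@H]1C=O | intermediate
28 | (3R,4S,5S,6S)-5-ethenyl-6-(propan-2-yl)-1-oxaspiro[2.5]octane-4-carboxylic acid | CC(C)[C@@H]1CC[C@]3(CO3)[C@@H](C(=O)O)[C@H]1C=C | intermediate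
29 | 2-(tert-butoxycarbonyl)prop-2-en-1-yl (3R,4S,5S,6S)-5-ethenyl-6-(propan-2-yl)-1-oxaspiro[2.5]octane-4-carboxylate | CC(C)[C@@H]1CC[C@]3(CO3)[C@@H](C(=O)OCC(=C)C(=O)OC(C)(C)C)[C@H]1C=C | intermediate
30 | tert-butyl (5aR,6S,9R,9aS)-1-oxo-6-(propan-2-yl)-1,3,5a,6,7,8,9,9a-octahydrospiro[2-benzoxepine-9,2'-oxirane]-4-carboxylate | CC(C)[C@@H]1CC[C@]3(CO3)[C@H]2C(=O)OCC(C(=O)OC(C)(C)C)=C[C@@H]12 | intermediate
31 | tert-butyl ester and mono-silyl ether of the target (name as in step 19) | CC(C)[C@@H]1CC[C@](O)(COC(=O)/C(=C/[C@@H]2C=C(CO[Si](C)(C)C(C)(C)C)CC[C@H]2C(C)C)CO)[C@H]2C(=O)OCC(C(=O)OC(C)(C)C)=C[C@@H]12 | intermediate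
32 | CNP0361406.4 (name as in step 20) | CC(C)[C@@H]1CC[C@](O)(COC(=O)/C(=C/[C@@H]2C=C(CO)CC[C@H]2C(C)C)CO)[C@H]2C(=O)OCC(C(=O)O)=C[C@@H]12 | target

**Step count and weak points**

Total step count: 20. Longest linear sequence: 11 steps (steps 1, 11 to 18, 19, 20; the branch through steps 2 to 9 is equally long), i.e. 55 % of the total.

The three steps most likely to fail:

Step 8 (the proposed new site-selective hydroxycarbonylation). It may give mixtures of mono- and dicarbonylation or erode the geometry. The fallback uses known chemistry; it sets out from 13 and comes back to the route at 15, bypassing 14 and step 9. Treatment of 13 with n-BuLi (2.2 equiv, THF, -78 °C) and paraformaldehyde gives the propargylic alcohol F1. Syn hydrostannation of F1 with Bu3SnH and PdCl2(PPh3)2 places tin on the carbon next to CH2OH, away from the branched ring substituent, and gives the (E)-2-stannyl allylic alcohol F2. Iododestannylation with I2 in CH2Cl2 at 0 °C proceeds with retention to the (E)-2-iodo allylic alcohol F3. Ordinary palladium-catalysed hydroxycarbonylation of this single alkenyl iodide (Pd(OAc)2, PPh3, CO, H2O, K2CO3, dioxane) then delivers 15 with the acid trans and CH2OH cis to the ring.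

Step 14 (regioselective silyl enol ether from the epoxy cyclobutanone). Deprotonation at C1 would open the epoxide by beta-elimination, and the cyclobutanone is sensitive. The fallback sets out from 20 and comes back at 27, avoiding strong base. Allylic hydroxylation of 20 with SeO2 (cat.) and t-BuOOH in CH2Cl2 occurs at the C7 methylene rather than the hindered C1 methine and gives the allylic alcohol F4. Ozonolysis (O3, then PPh3) converts F4 into the alpha-hydroxy cyclobutanone F5. Glycol-type cleavage of F5 with NaIO4 in THF–H2O opens the four-membered ring between C7 and C8 and gives acid aldehyde 27 directly.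

Step 19 (fragment union). The epoxide CH2 sits next to a quaternary carbon, and the allylic lactone of 30 may not tolerate warm carboxylate. The fallback changes the order of events; it sets out from 29 (with 15) and comes back at 31. The epoxide of the open-chain diene ester 29 is opened with acid 15 (Cs2CO3 cat., DMF, 50 °C) before any lactone exists, giving the coupled hydroxy ester F6. The seven-membered lactone is then closed on F6 by ring-closing metathesis with the second-generation Grubbs catalyst RuCl2(=CHPh)(PCy3)(1,3-dimesitylimidazolidin-2-ylidene); the two trisubstituted alkenes of the cyclohexenyl half are inert under these conditions, and 31 results.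

**Further compounds**

F1 | step 8 | 3-[(1S,6S)-3-{[(tert-butyldimethylsilyl)oxy]methyl}-6-(propan-2-yl)cyclohex-2-en-1-yl]prop-2-yn-1-ol | OCC#C[C@@H]1C=C(CO[Si](C)(C)C(C)(C)C)CC[C@H]1C(C)C
F2 | step 8 | (2E)-3-[(1S,6S)-3-{[(tert-butyldimethylsilyl)oxy]methyl}-6-(propan-2-yl)cyclohex-2-en-1-yl]-2-(tributylstannyl)prop-2-en-1-ol | CCCC[Sn](CCCC)(CCCC)/C(CO)=C/[C@@H]1C=C(CO[Si](C)(C)C(C)(C)C)CC[C@H]1C(C)C
F3 | step 8 | (2E)-3-[(1S,6S)-3-{[(tert-butyldimethylsilyl)oxy]methyl}-6-(propan-2-yl)cyclohex-2-en-1-yl]-2-iodoprop-2-en-1-ol | I/C(CO)=C/[C@@H]1C=C(CO[Si](C)(C)C(C)(C)C)CC[C@H]1C(C)C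
F4 | step 14 | (1R,2R,5S,6S)-8-methylidene-5-(propan-2-yl)spiro[bicyclo[4.2.0]octane-2,2'-oxiran]-7-ol (C7 epimers) | CC(C)[C@@H]1CC[C@]3(CO3)[C@H]2C(=C)C(O)[C@@H]12
F5 | step 14 | (1S,2R,5S,6S)-7-hydroxy-5-(propan-2-yl)spiro[bicyclo[4.2.0]octane-2,2'-oxiran]-8-one (C7 epimers) | CC(C)[C@@H]1CC[C@]3(CO3)[C@H]2C(=O)C(O)[C@@H]12
F6 | step 19 | 2-(tert-butoxycarbonyl)prop-2-en-1-yl (1S,2R,3S,6S)-2-({[(2E)-3-[(1S,6S)-3-{[(tert-butyldimethylsilyl)oxy]methyl}-6-(propan-2-yl)cyclohex-2-en-1-yl]-2-(hydroxymethyl)prop-2-enoyl]oxy}methyl)-6-ethenyl-2-hydroxy-3-(propan-2-yl)cyclohexane-1-carboxylate (ring-opened precursor of 31) | CC(C)[C@@H]1CC[C@](O)(COC(=O)/C(=C/[C@@H]2C=C(CO[Si](C)(C)C(C)(C)C)CC[C@H]2C(C)C)CO)[C@@H](C(=O)OCC(=C)C(=O)OC(C)(C)C)[C@H]1C=C
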